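## Structural features

The target is a single-ring compound: a γ-butyrolactone (O1, C2 carbonyl, C3, C4, C5) with an exocyclic methylene on C3, a free carboxylic acid on C4 and a 14-oxopentadecyl chain on C5 (thirteen CH2 groups ending in a methyl ketone). C4 and C5 are the only stereocentres; they are neighbours, both S, and hold the carboxyl group and the chain cis on the ring. The cis arrangement is the less stable one, and the C4 hydrogen is both α to the acid and allylic to the conjugated methylene, so base can epimerise C4 or move the double bond into the ring; the methylene lactone is also a Michael acceptor. The methyl ketone is a second enolisable carbonyl group and would interfere with enolate chemistry at C3, so it must stay masked until C3 has been functionalised. The chain is routine; the real difficulty is the cis C4/C5 pair in one absolute sense on a small ring with one labile centre, together with a late and mild entry of the methylene. The plan exploits that C3, C4 and C5 are contiguous and that C4 carries a one-carbon branch. Written as CH2–O, that branch can hold C2–C3 as a diazoacetate over a (Z) C4=C5 double bond, so a carbene at C3 bonds to C4 and C5 in one step; the C3–C5 bond made this way is temporary and is later exchanged for O1–C5.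

## Logic of the disconnections

24 ⇒ 22. The C3=CH2 bond is cut first and C3 is given a carboxyl group instead. The methylene is the most fragile part of 24, so it should be made last; 22 is a stable malonic-type acid. The forward step (through 23) is a decarboxylative Mannich condensation with formaldehyde and must run in weakly acidic buffer at room temperature, so that C4 is not epimerised and the double bond does not migrate.

22 ⇒ 20. The C3–CO2H bond is cut and the ketone is returned to its dioxolane. This leaves a lactone acid with an unfunctionalised C3. The forward carboxylation uses a base, so the ketone must be masked in 20 and C4 must stay a free carboxylate, whose α-hydrogen is not acidic; the acid work-up passes through 21 and unmasks the ketone.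

20 ⇒ 18. No skeletal bond is cut; the C4 carboxyl group is taken back to a primary alcohol, because only a CH2–O branch can act as the tether of the key step. The forward oxidation passes through 19, which is epimerisable at C4, so it must be fast and near neutral.

18 ⇒ 16 ⇒ 15. The O1–C5 bond is cut and the C3–C5 bond restored (via 17 and 16), turning the lactone into a cyclopropane-fused lactone whose ring oxygen sits on the C4 branch. The gain is that both stereocentres of 18 become carbons of one three-membered ring. Forward, iodide must break C3–C5 (not C3–C4) of 15 with inversion at C5, and the carboxylate of 17 must displace iodide with a second inversion, so the cis relation survives.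

15 ⇒ 14. C3–C4 and C3–C5 are cut together. Two rings and three stereocentres disappear and an achiral open-chain ester remains. The forward carbene addition must be face-selective (catalyst) and needs the Z alkene, whose geometry is copied into the C4/C5 relation.

14 ⇒ 12 ⇒ 10 + 11. The C=N2 unit is traced (via 13) to a C–Br bond, and the ester C–O bond is cut. This separates the two-carbon C2–C3 unit from the chain alcohol. Forward, acylation and diazo formation must avoid acid because of the dioxolane and the allylic ester.

10 ⇒ 9 ⇒ 7 + 6. The Z alkene is taken back to an alkyne and the C(sp)–C(sp3) bond beside it is cut, splitting the skeleton into a three-carbon and a fifteen-carbon piece. Forward, hydrogenation must stop at the cis alkene and 7 must react (as 8) at carbon.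

6 ⇒ 5 ⇒ 1 + 2. The dioxolane is returned to the ketone and the bond between the ketone α-carbon and the chain is cut (via 4 and 3), giving two bulk chemicals. Forward, only one end of 2 may react, which an excess of 2 secures.

## Other disconnections considered

Alternative 1: The cut is the O1–C5 bond, made as a C–H oxidation.
- Forward step: the half ester (3R)-3-(tert-butoxycarbonyl)-18-oxononadecanoic acid A1, with C4 already set, would be treated with H2O2 and a chiral Mn(pdp)(OTf)2-type catalyst. The bound carboxylate directs hydrogen abstraction from the γ-methylene (C5), and rebound through the carboxylate oxygen would close the lactone to tert-butyl (2S,3S)-5-oxo-2-(14-oxopentadecyl)oxolane-3-carboxylate A2.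
- In favour: C5 needs no prior functional group, only one stereocentre has to be made beforehand, no diazo compound is involved, and the ketone might stay unprotected in the oxidation. In step count to the lactone this is the better plan.
- Against: the C5–H bonds are β to an ester and so deactivated toward an electrophilic oxidant, while the chain offers a dozen unactivated methylenes; site selectivity rests on the directing group alone. The catalyst must also choose between two diastereotopic hydrogens against the substrate's trans preference, and a radical intermediate gives no geometric guarantee.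
- Comparison: the chosen plan fixes the C4/C5 relation by alkene geometry in a stereospecific concerted step, which is the firmer mechanistic basis. Both plans arrive at a cis lactone without the methylene and need the same late methylenation (equal), which for A2 follows ester cleavage and would meet a free ketone.

Alternative 2: The cut removes C2 as carbon monoxide (C2–C3 and C2–O1).
- Forward step: the syn alcohol (3R,4S)-3-({[tert-butyl(dimethyl)silyl]oxy}methyl)-17-(2-methyl-1,3-dioxolan-2-yl)heptadec-1-yn-4-ol A3 would react with CO over PdCl2, PPh3 and SnCl2. Carbonylative activation of the C5 hydroxyl at palladium, addition across the alkyne and protonolysis would give (4R,5S)-4-({[tert-butyl(dimethyl)silyl]oxy}methyl)-3-methylidene-5-[13-(2-methyl-1,3-dioxolan-2-yl)tridecyl]oxolan-2-one A4.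
- In favour: methylene, carbonyl and ring arrive together, so no enolate chemistry on the lactone is needed and the carboxylation/Mannich pair of the chosen plan disappears; on this point it is the better plan. The ring closure touches neither stereocentre.
- Against: both stereocentres must already be present in A3 with the syn relation, while common routes to branched homopropargylic alcohols favour anti, so the stereochemical problem is moved, not solved. CO pressure and a tin additive are needed, and after A4 the primary alcohol must be freed and oxidised beside the finished, sensitive methylene lactone.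
- Comparison: both plans carry the C4 branch as CH2O and the ketone as dioxolane (equal). The endgame is shorter, the front end probably longer, so the overall step economy is about equal.

Alternative 3: The cut is the bond from C4 to the carboxyl carbon; the C3=CH2 bond appears by fragmentation.
- Forward step: tert-butyl (2Z,4S)-4-{[(bromomethyl)(dimethyl)silyl]oxy}-17-(2-methyl-1,3-dioxolan-2-yl)-2-[(phenylsulfanyl)methyl]heptadec-2-enoate A5 would be treated with Bu3SnH and an initiator. The silylmethyl radical adds 5-exo to C4, and β-scission of the C–S bond leaves tert-butyl 2-{(4S,5S)-2,2-dimethyl-5-[13-(2-methyl-1,3-dioxolan-2-yl)tridecyl]-1,2-oxasilolan-4-yl}prop-2-enoate A6. Tamao oxidation, lactonisation and oxidation of the primary alcohol would follow.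
- In favour: the carboxyl carbon and the methylene come in one base-free step, which is better than the late methylenation of the chosen plan. The absolute configuration derives from one carbinol centre, as reliable a source as a chiral catalyst (equal). The usual trans preference of such closures on the oxasilolane corresponds to the cis lactone, so the intrinsic bias points the right way.
- Against: the size of that preference with an unbranched C5 substituent is uncertain; direct reduction and 6-endo closure compete; tin is stoichiometric; the peroxide-based C–Si oxidation must tolerate an electron-poor acrylate; and A5 needs a multistep assembly.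
- Comparison: relative configuration would come from substrate-controlled radical addition (a ratio) and not from stereospecific transfer of alkene geometry. The step count is probably similar or slightly higher.

Key step: step 7

Assumption: the facial preference of Rh2(5R-MEPY)4 for this long-chain (Z)-allylic diazoacetate is taken to be that known for short-chain (Z)-alkyl analogues; if the opposite sense arose, the 5S catalyst would be used.

Remark on the structures: the Z alkene of 14, the all-cis bicycle 15 and the (S,S)-cis target 24 are mutually consistent in carbon count and configuration, so no structure needs correcting; the one addition is the catalyst antipode (5R).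

## Route

Step 1
Reactants: 1 ethyl acetoacetate; 2 1,12-dibromododecane
Product: 5 15-bromopentadecan-2-one, via ethyl 2-acetyl-14-bromotetradecanoate 3 (not isolated), via 2-acetyl-14-bromotetradecanoic acid 4 (not isolated)
Conditions: NaOEt (1.0 equiv), 2 (3 equiv), EtOH, reflux; evaporate; 48% aq. HBr, AcOH, reflux
Reagents that add atoms: none
Why: Acetoacetic ester ketone synthesis: C-alkylation of the stabilised enolate by one end of the dibromide (the excess of 2 suppresses reaction at both ends and is recovered), then acid hydrolysis and loss of CO2 from the β-keto acid; HBr as the acid leaves the primary bromide intact.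

Step 2
Reactants: 5 15-bromopentadecan-2-one
Product: 6 2-(13-bromotridecyl)-2-methyl-1,3-dioxolane
Conditions: HOCH2CH2OH, p-TsOH (cat.), toluene, reflux, Dean–Stark trap
Reagents that add atoms: ethylene glycol (ethane-1,2-diol), `OCCO`
Why: Acid-catalysed ketalisation driven by azeotropic removal of water; the dioxolane shields the ketone from the acetylide base of step 3, the carbene of step 7 and the carboxylating base of step 11.

Step 3
Reactants: 7 prop-2-yn-1-ol; 6 2-(13-bromotridecyl)-2-methyl-1,3-dioxolane
Product: 9 16-(2-methyl-1,3-dioxolan-2-yl)hexadec-2-yn-1-ol, via dilithiated prop-2-yn-1-ol 8 (not isolated)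
Conditions: 7 (2.5 equiv), n-BuLi (5 equiv), THF/DMPU, −78 → 0 °C; then 6, 0 °C → rt; aq. NH4Cl
Reagents that add atoms: none
Why: The O,C-dianion reacts at its more nucleophilic acetylide carbon with the primary bromide (SN2 alkylation of an alkynyl anion in a dipolar cosolvent); the ketal is inert to the base.

Step 4
Reactants: 9 16-(2-methyl-1,3-dioxolan-2-yl)hexadec-2-yn-1-ol
Product: 10 (2Z)-16-(2-methyl-1,3-dioxolan-2-yl)hexadec-2-en-1-ol
Conditions: H2 (1 atm), Pd/CaCO3 poisoned with Pb(OAc)2, quinoline, EtOAc, rt
Reagents that add atoms: none
Why: Syn delivery of hydrogen from the poisoned palladium surface gives the Z alkene (cis-selective alkyne semi-hydrogenation); uptake is stopped after one equivalent to avoid over-reduction and Z/E drift.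

Step 5
Reactants: 10 (2Z)-16-(2-methyl-1,3-dioxolan-2-yl)hexadec-2-en-1-ol; 11 bromoacetyl bromide
Product: 12 (2Z)-16-(2-methyl-1,3-dioxolan-2-yl)hexadec-2-en-1-yl bromoacetate
Conditions: 11 (1.5 equiv), NaHCO3 (3 equiv), MeCN, 0 °C
Reagents that add atoms: none
Why: O-acylation of the primary allylic alcohol by the acyl bromide; solid bicarbonate takes up HBr, so neither the dioxolane nor the allylic ester meets acid.

Step 6
Reactants: 12 (2Z)-16-(2-methyl-1,3-dioxolan-2-yl)hexadec-2-en-1-yl bromoacetate
Product: 14 (2Z)-16-(2-methyl-1,3-dioxolan-2-yl)hexadec-2-en-1-yl diazoacetate, via N-alkylated ditosylhydrazine 13 (not isolated)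
Conditions: TsNHNHTs (2 equiv), DBU (5 equiv), THF, 0 °C
Reagents that add atoms: N,N'-ditosylhydrazine [N,N'-bis(4-methylbenzenesulfonyl)hydrazine], `Cc1ccc(cc1)S(=O)(=O)NNS(=O)(=O)c1ccc(C)cc1`
Why: The hydrazine anion is alkylated by the α-bromo ester and base then expels two sulfinate ions to leave the diazo group (diazoacetate synthesis from bromoacetates); no azide reagent and no acid is involved, and 14 is used promptly.

Step 7
Reactants: 14 (2Z)-16-(2-methyl-1,3-dioxolan-2-yl)hexadec-2-en-1-yl diazoacetate
Product: 15 (1S,5R,6S)-6-[13-(2-methyl-1,3-dioxolan-2-yl)tridecyl]-3-oxabicyclo[3.1.0]hexan-2-one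
Conditions: dirhodium tetrakis[methyl (5R)-2-oxopyrrolidine-5-carboxylate], Rh2(5R-MEPY)4 (1 mol %), CH2Cl2, reflux; 14 added over 10 h by syringe pump
Reagents that add atoms: none
Why: The catalyst takes up the diazo carbon, N2 leaves and the electrophilic rhodium-bound carbene is transferred to the tethered alkene in one concerted, asynchronous [2+1] event that forms C3–C4 and C3–C5 (target numbering); the closest known reaction type is the enantioselective intramolecular cyclopropanation of (Z)-allylic diazoacetates with chiral dirhodium carboxamidates of the Rh2(MEPY)4 type. The three-membered ring closes by this carbene addition, and the lactone ring closes with it because the three-atom ester tether lets the carbene carbon reach the nearer alkene carbon only in a five-membered, exo sense. The two ring-fusion centres (C1 and C5 of the bicycle) are necessarily cis, and which pair of alkene faces reacts is decided by the chiral ligand shell of the catalyst. C6 is fixed relative to C5 by stereospecific transfer of the Z geometry, which places the chain on the same side as the CH2O arm. The step needs cyclopropanation to win over carbene dimerisation, C–H insertion into the chain and ylide formation: slow addition keeps the diazo ester dilute, the carboxamidate ligands make the carbene selective for the nearby π bond, and the ketone is hidden as a dioxolane. It also needs high face selectivity, for which cis-disubstituted allylic diazoacetates are the best-matched substrates of this catalyst family; this is why the alkene is made by cis-selective semi-hydrogenation.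

Step 8
Reactants: 15 (1S,5R,6S)-6-[13-(2-methyl-1,3-dioxolan-2-yl)tridecyl]-3-oxabicyclo[3.1.0]hexan-2-one
Product: 16 (4R)-4-[(1R)-1-iodo-14-(2-methyl-1,3-dioxolan-2-yl)tetradecyl]oxolan-2-one
Conditions: MgI2 (3 equiv), THF/toluene, 70 °C; then sat. aq. NH4Cl, 0 °C
Reagents that add atoms: magnesium iodide, `[Mg+2].[I-].[I-]`
Why: Magnesium binds the lactone carbonyl and iodide attacks C6 of the bicycle (C5 of the target) opposite the breaking bond, so the cyclopropane bond that lies outside the lactone ring and overlaps with the carbonyl π system is cleaved with inversion (homo-conjugate opening of a Lewis-acid-activated cyclopropyl carbonyl compound); relief of ring strain drives the reaction and protonation on work-up gives the CH2 at C3.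

Step 9
Reactants: 16 (4R)-4-[(1R)-1-iodo-14-(2-methyl-1,3-dioxolan-2-yl)tetradecyl]oxolan-2-one
Product: 18 (4R,5S)-4-(hydroxymethyl)-5-[13-(2-methyl-1,3-dioxolan-2-yl)tridecyl]oxolan-2-one, via lithium iodo hydroxy carboxylate 17 (not isolated)
Conditions: LiOH·H2O (1.05 equiv), THF/H2O (3:1), 0 → 40 °C
Reagents that add atoms: lithium hydroxide, `[Li+].[OH-]`
Why: Hydroxide opens the γ-lactone and the freed carboxylate displaces the secondary iodide in a 5-exo-tet SN2 reaction, the second inversion at C5, which puts the chain cis to the CH2OH arm; the one equivalent of base ends up as neutral lithium iodide, so the new lactone is not saponified further.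

Step 10
Reactants: 18 (4R,5S)-4-(hydroxymethyl)-5-[13-(2-methyl-1,3-dioxolan-2-yl)tridecyl]oxolan-2-one
Product: 20 (2S,3S)-2-[13-(2-methyl-1,3-dioxolan-2-yl)tridecyl]-5-oxooxolane-3-carboxylic acid, via lactone aldehyde 19 (not isolated)
Conditions: TEMPO (cat.), NaOCl (cat.), NaClO2 (2 equiv), MeCN/sodium phosphate buffer (pH 6.7), 35 °C
Reagents that add atoms: sodium chlorite, `[Na+].[O-]Cl=O`
Why: Oxoammonium oxidation of the primary alcohol to the aldehyde and immediate chlorite oxidation to the acid; at pH 6.7 the aldehyde has neither the time nor the base to epimerise at C4, and the dioxolane is not hydrolysed.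

Step 11
Reactants: 20 (2S,3S)-2-[13-(2-methyl-1,3-dioxolan-2-yl)tridecyl]-5-oxooxolane-3-carboxylic acid
Product: 22 (2S,3S)-5-oxo-2-(14-oxopentadecyl)oxolane-3,4-dicarboxylic acid (C4 epimers), via ketal-protected dicarboxylic acid 21 (not isolated)
Conditions: MeOMgOCO2Me (2 M in DMF, excess), 130 °C; then 3 M HCl, THF, 0 °C → rt
Reagents that add atoms: methoxymagnesium methyl carbonate, `COC(=O)O[Mg]OC`; water, `O`
Why: Carboxylation of the lactone α-carbon, held as a magnesium chelate with the neighbouring carboxylate (chelation-driven α-carboxylation of γ-lactone acids); the ring C3 centre stays a carboxylate with a non-acidic α-hydrogen, so the cis arrangement is kept, and the acid work-up frees the diacid and hydrolyses the dioxolane before the sensitive methylene exists.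

Step 12
Reactants: 22 (2S,3S)-5-oxo-2-(14-oxopentadecyl)oxolane-3,4-dicarboxylic acid
Product: 24 allo-pertusaric acid [(2S,3S)-4-methylidene-5-oxo-2-(14-oxopentadecyl)oxolane-3-carboxylic acid], via Mannich adduct 23 (not isolated)
Conditions: 37% aq. HCHO, PhNHMe, NaOAc, AcOH, rt
Reagents that add atoms: formaldehyde, `C=O`
Why: The malonic-type acid adds to the iminium ion from formaldehyde and N-methylaniline, and the adduct loses CO2 and the amine to give the exocyclic alkene (decarboxylative Mannich methylenation); the buffered medium at room temperature neither epimerises the acid-bearing centre nor moves the double bond into the ring, and the methyl ketone enolises too slowly to compete.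

## Compound list

1 | ethyl acetoacetate | `CCOC(=O)CC(C)=O` | starting material
2 | 1,12-dibromododecane | `BrCCCCCCCCCCCCBr` | starting material
3 | ethyl 2-acetyl-14-bromotetradecanoate | `CCOC(=O)C(C(C)=O)CCCCCCCCCCCCBr` | intermediate (not isolated)
4 | 2-acetyl-14-bromotetradecanoic acid | `OC(=O)C(C(C)=O)CCCCCCCCCCCCBr` | intermediate (not isolated)
5 | 15-bromopentadecan-2-one | `CC(=O)CCCCCCCCCCCCCBr` | intermediate
6 | 2-(13-bromotridecyl)-2-methyl-1,3-dioxolane | `CC1(CCCCCCCCCCCCCBr)OCCO1` | intermediate
7 | prop-2-yn-1-ol | `C#CCO` | starting material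
8 | dilithiated prop-2-yn-1-ol (lithium 3-lithioprop-2-yn-1-olate) | `[Li]C#CCO[Li]` | intermediate (not isolated)
9 | 16-(2-methyl-1,3-dioxolan-2-yl)hexadec-2-yn-1-ol | `OCC#CCCCCCCCCCCCCCC1(C)OCCO1` | intermediate
10 | (2Z)-16-(2-methyl-1,3-dioxolan-2-yl)hexadec-2-en-1-ol | `OC/C=C\CCCCCCCCCCCCCC1(C)OCCO1` | intermediate
11 | bromoacetyl bromide | `O=C(Br)CBr` | starting material
12 | (2Z)-16-(2-methyl-1,3-dioxolan-2-yl)hexadec-2-en-1-yl bromoacetate | `BrCC(=O)OC/C=C\CCCCCCCCCCCCCC1(C)OCCO1` | intermediate
13 | (2Z)-16-(2-methyl-1,3-dioxolan-2-yl)hexadec-2-en-1-yl [1,2-bis(4-methylbenzenesulfonyl)hydrazinyl]acetate | `Cc1ccc(cc1)S(=O)(=O)NN(CC(=O)OC/C=C\CCCCCCCCCCCCCC2(C)OCCO2)S(=O)(=O)c1ccc(C)cc1` | intermediate (not isolated)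
14 | (2Z)-16-(2-methyl-1,3-dioxolan-2-yl)hexadec-2-en-1-yl diazoacetate | `[N-]=[N+]=CC(=O)OC/C=C\CCCCCCCCCCCCCC1(C)OCCO1` | intermediate (precursor of the key step)
15 | (1S,5R,6S)-6-[13-(2-methyl-1,3-dioxolan-2-yl)tridecyl]-3-oxabicyclo[3.1.0]hexan-2-one | `O=C1OC[C@H]2[C@@H]1[C@H]2CCCCCCCCCCCCCC3(C)OCCO3` | intermediate (product of the key step)
16 | (4R)-4-[(1R)-1-iodo-14-(2-methyl-1,3-dioxolan-2-yl)tetradecyl]oxolan-2-one | `O=C1C[C@H](CO1)[C@H](I)CCCCCCCCCCCCCC2(C)OCCO2` | intermediate
17 | lithium (3R,4R)-3-(hydroxymethyl)-4-iodo-17-(2-methyl-1,3-dioxolan-2-yl)heptadecanoate | `[Li+].[O-]C(=O)C[C@H](CO)[C@H](I)CCCCCCCCCCCCCC1(C)OCCO1` | intermediate (not isolated)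
18 | (4R,5S)-4-(hydroxymethyl)-5-[13-(2-methyl-1,3-dioxolan-2-yl)tridecyl]oxolan-2-one | `O=C1C[C@H](CO)[C@H](CCCCCCCCCCCCCC2(C)OCCO2)O1` | intermediate
19 | (2S,3S)-2-[13-(2-methyl-1,3-dioxolan-2-yl)tridecyl]-5-oxooxolane-3-carbaldehyde | `O=C1C[C@H](C=O)[C@H](CCCCCCCCCCCCCC2(C)OCCO2)O1` | intermediate (not isolated)
20 | (2S,3S)-2-[13-(2-methyl-1,3-dioxolan-2-yl)tridecyl]-5-oxooxolane-3-carboxylic acid | `O=C1C[C@H](C(=O)O)[C@H](CCCCCCCCCCCCCC2(C)OCCO2)O1` | intermediate
21 | (2S,3S)-2-[13-(2-methyl-1,3-dioxolan-2-yl)tridecyl]-5-oxooxolane-3,4-dicarboxylic acid (C4 epimers; magnesium chelate in the flask) | `O=C1C(C(=O)O)[C@H](C(=O)O)[C@H](CCCCCCCCCCCCCC2(C)OCCO2)O1` | intermediate (not isolated)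
22 | (2S,3S)-5-oxo-2-(14-oxopentadecyl)oxolane-3,4-dicarboxylic acid (C4 epimers) | `O=C1C(C(=O)O)[C@H](C(=O)O)[C@H](CCCCCCCCCCCCCC(C)=O)O1` | intermediate
23 | (2S,3S)-4-{[methyl(phenyl)amino]methyl}-5-oxo-2-(14-oxopentadecyl)oxolane-3,4-dicarboxylic acid | `O=C1C(CN(C)c2ccccc2)(C(=O)O)[C@H](C(=O)O)[C@H](CCCCCCCCCCCCCC(C)=O)O1` | intermediate (not isolated)
24 | allo-pertusaric acid, (2S,3S)-4-methylidene-5-oxo-2-(14-oxopentadecyl)oxolane-3-carboxylic acid | `C=C1C(=O)O[C@@H](CCCCCCCCCCCCCC(C)=O)[C@H]1C(=O)O` | target

## Step count and least certain steps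

Total step count: 12. Longest linear sequence: 12 steps (1 and 2 to 24); 7 and 11 enter as single building blocks.

Step 7 (key step). The most likely failures are incomplete face selection, if the long chain fits the catalyst pocket less well than short-chain models, and carbene dimerisation, if the diazo ester accumulates. The fallback replaces asymmetric catalysis by resolution; it sets out from 14 and returns at 15. Slow addition of 14 to copper bis(acetylacetonate), Cu(acac)2, in toluene at 100 °C would give the racemic all-cis bicyclic lactone F1. Heating F1 with (1S)-1-phenylethanamine and catalytic 2-hydroxypyridine in toluene would open it to two diastereomeric hydroxy amides, separable by chromatography or crystallisation: (1S,2R,3S)-2-(hydroxymethyl)-3-[13-(2-methyl-1,3-dioxolan-2-yl)tridecyl]-N-[(1S)-1-phenylethyl]cyclopropane-1-carboxamide F2 and its (1R,2S,3R) diastereomer F3. Anhydrous p-TsOH (1.1 equiv) in toluene at 70 °C would relactonise F2 by N→O acyl transfer onto the cis CH2OH group, releasing the amine and giving 15.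

Step 8. The singly activated cyclopropane may resist opening, or the Lewis acid and iodide may attack the dioxolane or the lactone alkyl–oxygen bond before the ring opens. The fallback removes the acid-sensitive group first and uses a stronger silyl activator; it sets out from 15 and returns at 18. PPTS in aqueous acetone would give (1S,5R,6S)-6-(14-oxopentadecyl)-3-oxabicyclo[3.1.0]hexan-2-one F4. Me3SiI (from Me3SiCl and NaI) in MeCN at 0 °C → rt would open it to (4R)-4-[(1R)-1-iodo-15-oxohexadecyl]oxolan-2-one F5. LiOH as in step 9 would pass through lithium (3R,4R)-3-(hydroxymethyl)-4-iodo-18-oxononadecanoate F6 to (4R,5S)-4-(hydroxymethyl)-5-(14-oxopentadecyl)oxolan-2-one F7, and ethylene glycol with PPTS in refluxing benzene would restore the dioxolane to give 18.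

Step 11. Prolonged heating with the basic magnesium reagent may erode the cis configuration, carboxylation may stay incomplete, or the diacid may lose CO2 during the acid work-up. The fallback makes the methylene before the acid and needs no carboxylation; it sets out from 18, bypasses steps 10 to 12 and returns at 24.
- t-BuPh2SiCl and imidazole in DMF would give (4R,5S)-4-({[tert-butyl(diphenyl)silyl]oxy}methyl)-5-[13-(2-methyl-1,3-dioxolan-2-yl)tridecyl]oxolan-2-one F8.
- LiN(iPr)2 in THF at −78 °C, then dimethyl(methylidene)ammonium iodide, would give the 3-[(dimethylamino)methyl] lactone F9.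
- MeI in MeOH would give the trimethylammonium iodide F10, and aqueous NaHCO3 would eliminate it to (4R,5S)-4-({[tert-butyl(diphenyl)silyl]oxy}methyl)-3-methylidene-5-[13-(2-methyl-1,3-dioxolan-2-yl)tridecyl]oxolan-2-one F11.
- HF·pyridine in THF would free (4R,5S)-4-(hydroxymethyl)-3-methylidene-5-[13-(2-methyl-1,3-dioxolan-2-yl)tridecyl]oxolan-2-one F12.
- CrO3/H2SO4 in aqueous acetone at 0 °C would oxidise the primary alcohol to the acid and hydrolyse the dioxolane in the same operation, giving 24.

Step 3. The poorly soluble, strongly basic dianion may give low conversion, with elimination from the long-chain bromide or O-alkylation competing. The fallback forms the propargylic C–C bond at the other end; it sets out from 6 and returns at 9. Lithium acetylide–ethylenediamine complex (LiC≡CH·H2NCH2CH2NH2) in DMSO at rt would give 2-methyl-2-(pentadec-14-yn-1-yl)-1,3-dioxolane F13; n-BuLi in THF at −78 °C followed by paraformaldehyde would hydroxymethylate the acetylide to 9.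

## Further compounds

F1 | step 7 | racemic all-cis 6-[13-(2-methyl-1,3-dioxolan-2-yl)tridecyl]-3-oxabicyclo[3.1.0]hexan-2-one (both enantiomers) | `O=C1OC[C@H]2[C@@H]1[C@H]2CCCCCCCCCCCCCC3(C)OCCO3.O=C1OC[C@@H]2[C@H]1[C@@H]2CCCCCCCCCCCCCC3(C)OCCO3`
F2 | step 7 | (1S,2R,3S)-2-(hydroxymethyl)-3-[13-(2-methyl-1,3-dioxolan-2-yl)tridecyl]-N-[(1S)-1-phenylethyl]cyclopropane-1-carboxamide | `C[C@H](NC(=O)[C@@H]2[C@H](CO)[C@@H]2CCCCCCCCCCCCCC3(C)OCCO3)c1ccccc1`
F3 | step 7 | (1R,2S,3R)-2-(hydroxymethyl)-3-[13-(2-methyl-1,3-dioxolan-2-yl)tridecyl]-N-[(1S)-1-phenylethyl]cyclopropane-1-carboxamide | `C[C@H](NC(=O)[C@H]2[C@@H](CO)[C@H]2CCCCCCCCCCCCCC3(C)OCCO3)c1ccccc1`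
F4 | step 8 | (1S,5R,6S)-6-(14-oxopentadecyl)-3-oxabicyclo[3.1.0]hexan-2-one | `O=C1OC[C@H]2[C@@H]1[C@H]2CCCCCCCCCCCCCC(C)=O`
F5 | step 8 | (4R)-4-[(1R)-1-iodo-15-oxohexadecyl]oxolan-2-one | `O=C1C[C@H](CO1)[C@H](I)CCCCCCCCCCCCCC(C)=O`
F6 | step 8 | lithium (3R,4R)-3-(hydroxymethyl)-4-iodo-18-oxononadecanoate | `[Li+].[O-]C(=O)C[C@H](CO)[C@H](I)CCCCCCCCCCCCCC(C)=O`
F7 | step 8 | (4R,5S)-4-(hydroxymethyl)-5-(14-oxopentadecyl)oxolan-2-one | `O=C1C[C@H](CO)[C@H](CCCCCCCCCCCCCC(C)=O)O1`
F8 | step 11 | (4R,5S)-4-({[tert-butyl(diphenyl)silyl]oxy}methyl)-5-[13-(2-methyl-1,3-dioxolan-2-yl)tridecyl]oxolan-2-one | `O=C1C[C@H](CO[Si](c2ccccc2)(c3ccccc3)C(C)(C)C)[C@H](CCCCCCCCCCCCCC4(C)OCCO4)O1`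
F9 | step 11 | (4R,5S)-4-({[tert-butyl(diphenyl)silyl]oxy}methyl)-3-[(dimethylamino)methyl]-5-[13-(2-methyl-1,3-dioxolan-2-yl)tridecyl]oxolan-2-one (C3 epimers) | `O=C1C(CN(C)C)[C@H](CO[Si](c2ccccc2)(c3ccccc3)C(C)(C)C)[C@H](CCCCCCCCCCCCCC4(C)OCCO4)O1`
F10 | step 11 | {[(4R,5S)-4-({[tert-butyl(diphenyl)silyl]oxy}methyl)-5-[13-(2-methyl-1,3-dioxolan-2-yl)tridecyl]-2-oxooxolan-3-yl]methyl}trimethylammonium iodide | `O=C1C(C[N+](C)(C)C)[C@H](CO[Si](c2ccccc2)(c3ccccc3)C(C)(C)C)[C@H](CCCCCCCCCCCCCC4(C)OCCO4)O1.[I-]`
F11 | step 11 | (4R,5S)-4-({[tert-butyl(diphenyl)silyl]oxy}methyl)-3-methylidene-5-[13-(2-methyl-1,3-dioxolan-2-yl)tridecyl]oxolan-2-one | `C=C1C(=O)O[C@@H](CCCCCCCCCCCCCC2(C)OCCO2)[C@H]1CO[Si](c3ccccc3)(c4ccccc4)C(C)(C)C`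
F12 | step 11 | (4R,5S)-4-(hydroxymethyl)-3-methylidene-5-[13-(2-methyl-1,3-dioxolan-2-yl)tridecyl]oxolan-2-one | `C=C1C(=O)O[C@@H](CCCCCCCCCCCCCC2(C)OCCO2)[C@H]1CO`
F13 | step 3 | 2-methyl-2-(pentadec-14-yn-1-yl)-1,3-dioxolane | `C#CCCCCCCCCCCCCCC1(C)OCCO1`
A1 | alternative 1 | (3R)-3-(tert-butoxycarbonyl)-18-oxononadecanoic acid | `OC(=O)C[C@H](C(=O)OC(C)(C)C)CCCCCCCCCCCCCCC(C)=O`
A2 | alternative 1 | tert-butyl (2S,3S)-5-oxo-2-(14-oxopentadecyl)oxolane-3-carboxylate | `O=C1C[C@H](C(=O)OC(C)(C)C)[C@H](CCCCCCCCCCCCCC(C)=O)O1`
A3 | alternative 2 | (3R,4S)-3-({[tert-butyl(dimethyl)silyl]oxy}methyl)-17-(2-methyl-1,3-dioxolan-2-yl)heptadec-1-yn-4-ol | `C#C[C@H](CO[Si](C)(C)C(C)(C)C)[C@@H](O)CCCCCCCCCCCCCC1(C)OCCO1`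
A4 | alternative 2 | (4R,5S)-4-({[tert-butyl(dimethyl)silyl]oxy}methyl)-3-methylidene-5-[13-(2-methyl-1,3-dioxolan-2-yl)tridecyl]oxolan-2-one | `C=C1C(=O)O[C@@H](CCCCCCCCCCCCCC2(C)OCCO2)[C@H]1CO[Si](C)(C)C(C)(C)C`
A5 | alternative 3 | tert-butyl (2Z,4S)-4-{[(bromomethyl)(dimethyl)silyl]oxy}-17-(2-methyl-1,3-dioxolan-2-yl)-2-[(phenylsulfanyl)methyl]heptadec-2-enoate | `CC(C)(C)OC(=O)/C(CSc1ccccc1)=C/[C@@H](O[Si](C)(C)CBr)CCCCCCCCCCCCCC2(C)OCCO2`
A6 | alternative 3 | tert-butyl 2-{(4S,5S)-2,2-dimethyl-5-[13-(2-methyl-1,3-dioxolan-2-yl)tridecyl]-1,2-oxasilolan-4-yl}prop-2-enoate | `CC(C)(C)OC(=O)C(=C)[C@@H]1C[Si](C)(C)O[C@H]1CCCCCCCCCCCCCC2(C)OCCO2`
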